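## Analysis of the target

(6Z)-Neomanoalide (30) is a sesterterpenoid with a ring at each end: a furan-2(5H)-one (ring A: O1, C2(=O), C3H=C4, C5H) and a 2,6,6-trimethylcyclohexene (ring B). The two are joined by the chain C6H2–C7H=C8(CH2OH)–C9H2–C10H2–C11H=C12(CH3)–C13H2–C14H2. The only stereocentre is C5 (R), the γ-carbon of the butenolide. It is isolated, so no other centre can relay configuration to it, and its hydrogen is vinylogously acidic once the butenolide exists. Two alkene geometries must be set: Z at C7=C8 (C6 cis to the hydroxymethyl group) and E at C11=C12. The sensitive groups are the butenolide (base, nucleophiles), two primary allylic alcohols that must be told apart during the synthesis, and three electron-rich alkenes (C7=C8, C11=C12, the tetrasubstituted ring B alkene) that tolerate neither strong acid nor unselective oxidants. The hard part is to create C5 enantioselectively next to an unbranched CH2 group without passing through intermediates in which C5 is enolisable. The feature used is that C4 carries CH2OH next to C5: C2, C3, C4 and this CH2OH form a succinate-derived unit, and a C4=C5 alkene in that unit is a 2-substituted allylic alcohol whose epoxide has the C2 carboxyl three atoms from C5.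

## Retrosynthetic reasoning

Ring A unsaturation and protecting groups (30 ⇒ 29 ⇒ 28 ⇒ 27 ⇒ 26). The two hydroxyls are masked as silyl ethers (29) and the C3=C4 double bond is traced back to a tertiary C4 hydroxyl (27, activated as 28). Removing the double bond first takes away the acidity of C5–H, so C5 meets base only once, in the penultimate step. The forward steps have to silylate the primary hydroxyl of 26 selectively, eliminate the C4 oxygen towards C3 only, and cleave both silyl ethers without a basic fluoride source.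

Lactone C–O bond (26 ⇒ 24). The O1–C5 bond is cut so that C5 becomes an oxirane carbon and O1 the carbonyl oxygen of a tert-butyl ester at C2. This is the place to cut because it turns an isolated oxygen-bearing stereocentre into one carbon of an epoxy alcohol, a unit that can be made in high enantiomeric purity. The forward reaction must open the oxirane at C5 and not at the tertiary C4, with clean inversion, and must shed the tert-butyl group.

Oxirane oxygen and ester oxidation level (24 ⇒ 23 ⇒ 22). Removing the oxirane oxygen gives allylic alcohol 23, an (E)-2,3-disubstituted allylic alcohol of the type that asymmetric epoxidation handles well. 23 comes from diester 22 by reduction of the conjugated methyl ester alone. The tert-butyl/methyl pair is chosen so that hydride distinguishes the two esters and so that the γ-hydroxy ester in 23 and 24 does not lactonise early.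

C4=C5 alkene (22 ⇒ 21 + 20; 20 ⇒ 17 + 18). The trisubstituted alkene is cut by a Wittig disconnection into aldehyde 21 and ylide 20, which carries C2, C3, C4 and the future C4 hydroxymethyl carbon in one piece. A stabilised α-substituted ylide gives the E geometry that the epoxidation needs and is mild enough for a β,γ-unsaturated aldehyde. Ylide 20 is cut at C3–C4 into ylide 17 and bromo ester 18.

C6–C7 bond (21 ⇒ 16 ⇒ 14 + 4). Aldehyde 21 is the oxidation product of homoallylic alcohol 16. Cutting C6–C7 gives vinyl iodide 14 and oxirane 4, which supplies C5 and C6. The forward reaction must keep the alkene geometry through halogen–metal exchange and must not let the neighbouring silyl group migrate to carbon.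

C8–C9 bond and the vinylic iodide (14 ⇒ 13 ⇒ 10 + 9). The Z-trisubstituted alkene is cut at C8–C9 and at C7–I. Anti addition of Grignard reagent 10 to the magnesium alkoxide 11 of propargyl alcohol 9 places magnesium cis to the CH2O group (12), and iodination then gives 13. The geometry of C7=C8 is fixed mechanistically rather than by a selective olefination.

The E-alkene C11=C12 (10 ⇐ 8 ⇐ 7 ⇒ 3 + 4; 3 ⇒ 1). Alcohol 7 is cut at C10–C11 and at the C12–CH3 bond. Syn methylalumination of alkyne 3, followed by opening of oxirane 4, gives the E geometry without isomer separation. Alkyne 3 comes from the methyl ketone 1, whose methyl carbon becomes C11.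

## Alternatives that were turned down

Alternative 1: The C7=C8 alkene is hidden in a six-membered cyclic acetal. The bonds cut are C7–C8 and the bond from C8 to the future hydroxymethyl carbon, both made by inserting one carbon into the enol ether of (2R)-2-[(triisopropylsilyl)ethynyl]-2,3-dihydrofuran A2. The forward key step is dihalocarbene addition to the enol ether and alcoholytic opening of the gem-dibromocyclopropane, giving the ring-expanded bromo acetal (6R)-3-bromo-2-methoxy-6-[(triisopropylsilyl)ethynyl]-5,6-dihydro-2H-pyran A1.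
- For it: the ring enforces the Z geometry, the vinylic bromine is a handle for attaching C9–C14 and ring B, and the acetal carbon is the C8 hydroxymethyl group at the aldehyde level. No skipped enal is needed, and on that point it is stronger than the chosen route, which must handle 21.
- Against it: the key step creates no stereocentre, so C5 must already be present in A2, which needs its own asymmetric synthesis. After A1 the butenolide must still be built from the silylalkyne over several steps, an sp2–sp3 coupling must succeed on a hindered α-alkoxy bromoalkene, and reductive opening of the acetal frees two primary alcohols at once.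
- Comparison: the chosen route fixes the same geometry in one stereospecific step (step 4) and spends its effort on one event that makes the C5–O bond, the ring and the final configuration together. The linear sequence should be shorter.

Alternative 2: C8–C9 and C6–C7 are made in one flask. Grignard reagent 10 adds to alkoxide 11 as in step 4, but the alkenylmagnesium 12 is not iodinated; it opens methyl (2R)-oxirane-2-carboxylate A4 at its CH2 carbon. The product is methyl (2R,4Z,8E)-2-hydroxy-5-(hydroxymethyl)-9-methyl-11-(2,6,6-trimethylcyclohex-1-en-1-yl)undeca-4,8-dienoate A3.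
- For it: it is the most convergent opening. C5 comes from the chiral pool without an asymmetric step, the Z geometry comes from the same carbomagnesiation, and the skipped enal is avoided. Up to A3 it is clearly stronger in step economy.
- Against it: 12 is a chelated, sluggish nucleophile that must attack the epoxide CH2 in the presence of a methyl ester. In A3 the stereocentre sits α to that ester, whose carbon is the future C4. To reach the butenolide this carbon must become a ketone bearing CH2O, and C2–C3 must be added by acylation and olefination. C5 is then an enolisable α-acyloxy ketone centre during basic steps, and three hydroxyls must be told apart.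
- Comparison: in the chosen route C5 is never next to a carbonyl group until ring A is complete, and C2, C3, C4 and the C4 hydroxymethyl carbon arrive together in ylide 20.

Alternative 3: C4–C5 and O1–C2 are formed at once. An alkenylchromium made from methyl (2Z)-4-[(tert-butyldimethylsilyl)oxy]-3-iodobut-2-enoate A6 (divalent chromium, a nickel co-catalyst and a chiral oxazoline–sulfonamide ligand) adds to (3Z,7E)-4-{[(tert-butyldimethylsilyl)oxy]methyl}-8-methyl-10-(2,6,6-trimethylcyclohex-1-en-1-yl)deca-3,7-dienal A7. The chromium alkoxide closes onto the cis ester and gives the bis(tert-butyldimethylsilyl) ether of the target, A5.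
- For it: it is the shortest route. From an aldehyde of the same type as 21 only the coupling and a desilylation remain, so it saves about five steps.
- Against it: the configuration at C5 depends entirely on ligand control in an addition to an unbranched, β,γ-unsaturated aliphatic aldehyde, a substrate type for which high selectivity cannot be assumed. The enal must survive Lewis-acidic metal salts. The alkenylmetal from A6 has a silyloxy group β to the metal and can collapse to an allenoate.
- Comparison: the chosen route sets C5 by an epoxidation whose facial selectivity is predictable for this substrate class and then transfers it stereospecifically. It pays for this with more steps.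

Key step: step 12

Remark on the chemistry: the C8 hydroxymethyl group is carried as a triisopropylsilyl ether, because it sits cis to a vinyllithium in step 6 and must survive a Lewis acid in step 12; compounds 1, 4, 9, 17 and 18 are taken as purchasable.

## Route

Step 1
Reactants: 1 dihydro-β-ionone, 4-(2,6,6-trimethylcyclohex-1-en-1-yl)butan-2-one
Product: 3 2-(but-3-yn-1-yl)-1,3,3-trimethylcyclohex-1-ene, via enol phosphate 2 (not isolated)
Conditions: LiN(iPr)2 (1.05 equiv), THF, −78 °C; ClP(O)(OEt)2, −78 °C → rt; LiN(iPr)2 (2.3 equiv), −78 °C → rt; aq. NH4Cl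
Reagents that add atoms: none
Why: One-pot conversion of a methyl ketone into a terminal alkyne through its kinetic enol phosphate: deprotonation at the methyl group, O-phosphorylation to 2, then double elimination with two further equivalents of amide base. The tetrasubstituted ring alkene is inert to these conditions.

Step 2
Reactants: 3 2-(but-3-yn-1-yl)-1,3,3-trimethylcyclohex-1-ene; 4 ethylene oxide
Product: 7 (3E)-4-methyl-6-(2,6,6-trimethylcyclohex-1-en-1-yl)hex-3-en-1-ol, via alkenylalane 5 (not isolated), via lithium alanate 6 (not isolated)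
Conditions: Me3Al (2.5 equiv), Cp2ZrCl2 (0.25 equiv), CH2Cl2, 0 °C → rt; volatiles removed; n-BuLi (1.0 equiv), hexane, 0 °C; 4 (excess), THF, −30 °C → rt; dil. HCl
Reagents that add atoms: trimethylaluminium, C[Al](C)C
Why: Negishi carboalumination adds methyl and aluminium syn across the alkyne with aluminium on the terminal carbon (5). The alanate 6 transfers its alkenyl group to ethylene oxide with retention, so C11=C12 is formed as the E isomer.

Step 3
Reactants: 7 (3E)-4-methyl-6-(2,6,6-trimethylcyclohex-1-en-1-yl)hex-3-en-1-ol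
Product: 8 2-[(3E)-6-bromo-3-methylhex-3-en-1-yl]-1,3,3-trimethylcyclohex-1-ene
Conditions: CBr4, PPh3, CH2Cl2, 0 °C
Reagents that add atoms: carbon tetrabromide, BrC(Br)(Br)Br
Why: Appel reaction under neutral conditions; a primary homoallylic alcohol is brominated without transposition and neither alkene is touched.

Step 4
Reactants: 8 2-[(3E)-6-bromo-3-methylhex-3-en-1-yl]-1,3,3-trimethylcyclohex-1-ene; 9 propargyl alcohol
Product: 13 (2Z)-3-iodo-2-[(3E)-4-methyl-6-(2,6,6-trimethylcyclohex-1-en-1-yl)hex-3-en-1-yl]prop-2-en-1-ol, via Grignard reagent 10 (not isolated), via chloromagnesium propynolate 11 (not isolated), via alkenylmagnesium species 12 (not isolated)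
Conditions: 8, Mg, THF, 35 °C; separately 9, iPrMgCl (1.0 equiv), THF, −20 → 0 °C; 10 (1.3 equiv) added to 11, CuI (0.1 equiv), THF, 0 °C → rt; I2, −20 → 0 °C; aq. Na2S2O3/NH4Cl
Reagents that add atoms: iodine, II
Why: Copper-catalysed anti carbomagnesiation of a propargylic magnesium alkoxide puts the alkyl group on the internal carbon and magnesium on the terminal carbon, cis to CH2O, in the chelated species 12. Iodine cleaves the C–Mg bond with retention, which fixes the C7=C8 geometry. The alkoxide is preformed with a sacrificial Grignard reagent so that 10 is not spent on the hydroxyl proton.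

Step 5
Reactants: 13 (2Z)-3-iodo-2-[(3E)-4-methyl-6-(2,6,6-trimethylcyclohex-1-en-1-yl)hex-3-en-1-yl]prop-2-en-1-ol
Product: 14 {[(2Z)-3-iodo-2-[(3E)-4-methyl-6-(2,6,6-trimethylcyclohex-1-en-1-yl)hex-3-en-1-yl]prop-2-en-1-yl]oxy}tri(propan-2-yl)silane
Conditions: TIPSCl, imidazole, DMF, rt
Reagents that add atoms: chlorotri(propan-2-yl)silane, CC(C)[Si](Cl)(C(C)C)C(C)C
Why: Standard silylation of a primary allylic alcohol. The bulky triisopropylsilyl group is chosen because it resists 1,4 O→C migration to the cis vinyl anion of step 6 and Lewis acid in step 12.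

Step 6
Reactants: 14 {[(2Z)-3-iodo-2-[(3E)-4-methyl-6-(2,6,6-trimethylcyclohex-1-en-1-yl)hex-3-en-1-yl]prop-2-en-1-yl]oxy}tri(propan-2-yl)silane; 4 ethylene oxide
Product: 16 (3Z,7E)-8-methyl-4-{[(triisopropylsilyl)oxy]methyl}-10-(2,6,6-trimethylcyclohex-1-en-1-yl)deca-3,7-dien-1-ol, via alkenyllithium 15 (not isolated)
Conditions: t-BuLi (2.1 equiv), Et2O, −78 °C; 4 (excess), −78 → 0 °C; aq. NH4Cl
Reagents that add atoms: none
Why: Iodine–lithium exchange proceeds with retention of alkene geometry, and the alkenyllithium 15 opens ethylene oxide at carbon to form C6–C7; this is the usual homologation of alkenyllithiums to homoallylic alcohols.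

Step 7
Reactants: 17 methyl (triphenyl-λ5-phosphanylidene)acetate; 18 tert-butyl bromoacetate
Product: 20 4-tert-butyl 1-methyl 2-(triphenyl-λ5-phosphanylidene)butanedioate, via phosphonium bromide 19 (not isolated)
Conditions: 17 (2.0 equiv), 18 (1.0 equiv), EtOAc, 70 °C; filtration
Reagents that add atoms: none
Why: C-alkylation of the stabilised ylide by the α-bromo ester gives salt 19, which a second equivalent of 17 deprotonates (transylidation). The by-product phosphonium salt precipitates and is filtered off.

Step 8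
Reactants: 16 (3Z,7E)-8-methyl-4-{[(triisopropylsilyl)oxy]methyl}-10-(2,6,6-trimethylcyclohex-1-en-1-yl)deca-3,7-dien-1-ol
Product: 21 (3Z,7E)-8-methyl-4-{[(triisopropylsilyl)oxy]methyl}-10-(2,6,6-trimethylcyclohex-1-en-1-yl)deca-3,7-dienal
Conditions: Dess–Martin periodinane, NaHCO3, CH2Cl2, 0 °C → rt; used crude
Reagents that add atoms: none
Why: Buffered Dess–Martin oxidation is the usual way to make β,γ-unsaturated aldehydes without moving the double bond into conjugation; 21 is carried on at once.

Step 9
Reactants: 21 (3Z,7E)-8-methyl-4-{[(triisopropylsilyl)oxy]methyl}-10-(2,6,6-trimethylcyclohex-1-en-1-yl)deca-3,7-dienal; 20 4-tert-butyl 1-methyl 2-(triphenyl-λ5-phosphanylidene)butanedioate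
Product: 22 4-tert-butyl 1-methyl (2E)-2-[(3Z,7E)-8-methyl-4-{[(triisopropylsilyl)oxy]methyl}-10-(2,6,6-trimethylcyclohex-1-en-1-yl)deca-3,7-dien-1-ylidene]butanedioate
Conditions: 20 (1.5 equiv), CH2Cl2, rt
Reagents that add atoms: none
Why: Wittig reaction of an α-substituted ester-stabilised ylide with an unbranched aldehyde; such ylides give the E-trisubstituted alkene with the aldehyde chain trans to CO2Me. The neutral ylide is too weakly basic to conjugate the skipped enal quickly.

Step 10
Reactants: 22 4-tert-butyl 1-methyl (2E)-2-[(3Z,7E)-8-methyl-4-{[(triisopropylsilyl)oxy]methyl}-10-(2,6,6-trimethylcyclohex-1-en-1-yl)deca-3,7-dien-1-ylidene]butanedioate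
Product: 23 tert-butyl (3E,6Z,10E)-3-(hydroxymethyl)-11-methyl-7-{[(triisopropylsilyl)oxy]methyl}-13-(2,6,6-trimethylcyclohex-1-en-1-yl)trideca-3,6,10-trienoate
Conditions: iBu2AlH (2.2 equiv), CH2Cl2, −78 °C; aq. potassium sodium tartrate (KNaC4H4O6)
Reagents that add atoms: none
Why: 1,2-Reduction of the conjugated methyl ester by iBu2AlH. The tert-butyl ester is sterically shielded and should survive at −78 °C, and it keeps the new γ-hydroxy ester from lactonising.

Step 11
Reactants: 23 tert-butyl (3E,6Z,10E)-3-(hydroxymethyl)-11-methyl-7-{[(triisopropylsilyl)oxy]methyl}-13-(2,6,6-trimethylcyclohex-1-en-1-yl)trideca-3,6,10-trienoate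
Product: 24 tert-butyl 2-[(2S,3S)-2-(hydroxymethyl)-3-{(2Z,6E)-7-methyl-3-{[(triisopropylsilyl)oxy]methyl}-9-(2,6,6-trimethylcyclohex-1-en-1-yl)nona-2,6-dien-1-yl}oxiran-2-yl]acetate
Conditions: Ti(OiPr)4 (0.1 equiv), L-(+)-diethyl tartrate (0.12 equiv), t-BuOOH (2 equiv, in isooctane), 4 Å molecular sieves, CH2Cl2, −20 °C
Reagents that add atoms: tert-butyl hydroperoxide, CC(C)(C)OO
Why: Sharpless asymmetric epoxidation; only the alkene of the free allylic alcohol is reached by the titanium-bound peroxide, so C7=C8, C11=C12 and ring B stay intact. With L-(+)-diethyl tartrate an (E)-2,3-disubstituted allylic alcohol is epoxidised on the face that gives the (2S,3S)-oxirane (C4 S, C5 S), by analogy with (E)-2-methylalk-2-en-1-ols.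

Step 12
Reactants: 24 tert-butyl 2-[(2S,3S)-2-(hydroxymethyl)-3-{(2Z,6E)-7-methyl-3-{[(triisopropylsilyl)oxy]methyl}-9-(2,6,6-trimethylcyclohex-1-en-1-yl)nona-2,6-dien-1-yl}oxiran-2-yl]acetate
Product: 26 (4S,5R)-4-hydroxy-4-(hydroxymethyl)-5-{(2Z,6E)-7-methyl-3-{[(triisopropylsilyl)oxy]methyl}-9-(2,6,6-trimethylcyclohex-1-en-1-yl)nona-2,6-dien-1-yl}oxolan-2-one, via dialkoxycarbenium zwitterion 25 (not isolated)
Conditions: BF3·OEt2 (0.3 equiv), CH2Cl2, −78 → −20 °C; Et3N, then aq. NaHCO3
Reagents that add atoms: none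
Why: BF3 binds the oxirane oxygen of 24, and the carbonyl oxygen of the tert-butyl ester attacks C5 from the side opposite the breaking C5–O bond to give the cyclic dialkoxycarbenium zwitterion 25; loss of 2-methylpropene and proton transfer to the boron-bound alkoxide release lactone 26 and the Lewis acid. The closest known reaction type is the acid-promoted lactonisation of β,γ-epoxy esters and acids to β-hydroxy-γ-lactones, together with epoxide openings by tert-butyl esters and tert-butyl carbonates that end with loss of the tert-butyl group as the alkene. The five-membered ring closes in the 5-endo epoxide-opening mode, with both oxirane carbons in the new ring; the 4-exo alternative at C4 would give a β-lactone and is not expected to compete. The one stereocentre formed in its final state is C5: it arises by stereospecific inversion of the (S)-oxirane carbon set in step 11 and becomes 5R, while C4 keeps its oxygen and configuration and is removed in step 14. The step needs regioselectivity for C5 over the tertiary C4, which the tether length secures. It also needs the SN2-type opening to outrun ionisation at C4 and the hydride shift that would follow; the two electron-withdrawing groups on C4 (CH2OH and CH2CO2tBu) and the low temperature work against that ionisation. A sub-stoichiometric amount of Lewis acid at −78 to −20 °C should leave the silyl ether, the two trisubstituted alkenes and the ring B alkene untouched.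

Step 13
Reactants: 26 (4S,5R)-4-hydroxy-4-(hydroxymethyl)-5-{(2Z,6E)-7-methyl-3-{[(triisopropylsilyl)oxy]methyl}-9-(2,6,6-trimethylcyclohex-1-en-1-yl)nona-2,6-dien-1-yl}oxolan-2-one
Product: 27 (4S,5R)-4-{[(tert-butyldimethylsilyl)oxy]methyl}-4-hydroxy-5-{(2Z,6E)-7-methyl-3-{[(triisopropylsilyl)oxy]methyl}-9-(2,6,6-trimethylcyclohex-1-en-1-yl)nona-2,6-dien-1-yl}oxolan-2-one
Conditions: TBSCl (1.2 equiv), imidazole, DMF, 0 °C
Reagents that add atoms: tert-butylchlorodimethylsilane, CC(C)(C)[Si](C)(C)Cl
Why: Selective silylation of the primary hydroxyl beside a tertiary one. Capping it also stops transfer of the lactone acyl group to this oxygen and its mesylation in step 14.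

Step 14
Reactants: 27 (4S,5R)-4-{[(tert-butyldimethylsilyl)oxy]methyl}-4-hydroxy-5-{(2Z,6E)-7-methyl-3-{[(triisopropylsilyl)oxy]methyl}-9-(2,6,6-trimethylcyclohex-1-en-1-yl)nona-2,6-dien-1-yl}oxolan-2-one
Product: 29 (5R)-4-{[(tert-butyldimethylsilyl)oxy]methyl}-5-{(2Z,6E)-7-methyl-3-{[(triisopropylsilyl)oxy]methyl}-9-(2,6,6-trimethylcyclohex-1-en-1-yl)nona-2,6-dien-1-yl}furan-2(5H)-one, via mesylate 28 (not isolated)
Conditions: MsCl (3 equiv), Et3N (6 equiv), CH2Cl2, −20 → 0 °C
Reagents that add atoms: none
Why: Sulfene-mediated mesylation reaches even the tertiary β-hydroxyl and gives 28, which eliminates by an E1cB pathway through the lactone enolate, so the double bond can form only between C3 and C4. C5–H is not on this pathway, and a mild amine base at low temperature should leave the γ-stereocentre intact.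

Step 15
Reactants: 29 (5R)-4-{[(tert-butyldimethylsilyl)oxy]methyl}-5-{(2Z,6E)-7-methyl-3-{[(triisopropylsilyl)oxy]methyl}-9-(2,6,6-trimethylcyclohex-1-en-1-yl)nona-2,6-dien-1-yl}furan-2(5H)-one
Product: 30 (6Z)-neomanoalide, (5R)-4-(hydroxymethyl)-5-[(2Z,6E)-3-(hydroxymethyl)-7-methyl-9-(2,6,6-trimethylcyclohex-1-en-1-yl)nona-2,6-dien-1-yl]furan-2(5H)-one
Conditions: HF·pyridine, pyridine, THF, 0 °C → rt; aq. NaHCO3
Reagents that add atoms: none
Why: Fluoride cleavage of both primary silyl ethers under buffered, weakly acidic conditions; this avoids basic fluoride sources that could deprotonate C5 of the butenolide.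

## Compound list

1 | dihydro-β-ionone, 4-(2,6,6-trimethylcyclohex-1-en-1-yl)butan-2-one | CC1=C(CCC(C)=O)C(C)(C)CCC1 | starting material
2 | diethyl 4-(2,6,6-trimethylcyclohex-1-en-1-yl)but-1-en-2-yl phosphate | C=C(CCC1=C(C)CCCC1(C)C)OP(=O)(OCC)OCC | intermediate (not isolated)
3 | 2-(but-3-yn-1-yl)-1,3,3-trimethylcyclohex-1-ene | C#CCCC1=C(C)CCCC1(C)C | intermediate
4 | ethylene oxide (oxirane) | C1CO1 | starting material
5 | [(1E)-2-methyl-4-(2,6,6-trimethylcyclohex-1-en-1-yl)but-1-en-1-yl]dimethylalumane | C[Al](C)/C=C(\C)CCC1=C(C)CCCC1(C)C | intermediate (not isolated)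
6 | lithium butyl(dimethyl)[(1E)-2-methyl-4-(2,6,6-trimethylcyclohex-1-en-1-yl)but-1-en-1-yl]aluminate | [Li+].CCCC[Al-](C)(C)/C=C(\C)CCC1=C(C)CCCC1(C)C | intermediate (not isolated)
7 | (3E)-4-methyl-6-(2,6,6-trimethylcyclohex-1-en-1-yl)hex-3-en-1-ol | OCC/C=C(\C)CCC1=C(C)CCCC1(C)C | intermediate
8 | 2-[(3E)-6-bromo-3-methylhex-3-en-1-yl]-1,3,3-trimethylcyclohex-1-ene | BrCC/C=C(\C)CCC1=C(C)CCCC1(C)C | intermediate
9 | propargyl alcohol (prop-2-yn-1-ol) | C#CCO | starting material
10 | [(3E)-4-methyl-6-(2,6,6-trimethylcyclohex-1-en-1-yl)hex-3-en-1-yl]magnesium bromide | Br[Mg]CC/C=C(\C)CCC1=C(C)CCCC1(C)C | intermediate (not isolated)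
11 | chloromagnesium prop-2-yn-1-olate | C#CCO[Mg]Cl | intermediate (not isolated)
12 | bromo{(1Z)-3-[(chloromagnesio)oxy]-2-[(3E)-4-methyl-6-(2,6,6-trimethylcyclohex-1-en-1-yl)hex-3-en-1-yl]prop-1-en-1-yl}magnesium | Cl[Mg]OC/C(CC/C=C(\C)CCC1=C(C)CCCC1(C)C)=C\[Mg]Br | intermediate (not isolated)
13 | (2Z)-3-iodo-2-[(3E)-4-methyl-6-(2,6,6-trimethylcyclohex-1-en-1-yl)hex-3-en-1-yl]prop-2-en-1-ol | OC/C(CC/C=C(\C)CCC1=C(C)CCCC1(C)C)=C\I | intermediate
14 | {[(2Z)-3-iodo-2-[(3E)-4-methyl-6-(2,6,6-trimethylcyclohex-1-en-1-yl)hex-3-en-1-yl]prop-2-en-1-yl]oxy}tri(propan-2-yl)silane | CC(C)[Si](OC/C(CC/C=C(\C)CCC1=C(C)CCCC1(C)C)=C\I)(C(C)C)C(C)C | intermediate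
15 | {(1Z)-2-[(3E)-4-methyl-6-(2,6,6-trimethylcyclohex-1-en-1-yl)hex-3-en-1-yl]-3-[(triisopropylsilyl)oxy]prop-1-en-1-yl}lithium | [Li]/C=C(\CO[Si](C(C)C)(C(C)C)C(C)C)CC/C=C(\C)CCC1=C(C)CCCC1(C)C | intermediate (not isolated)
16 | (3Z,7E)-8-methyl-4-{[(triisopropylsilyl)oxy]methyl}-10-(2,6,6-trimethylcyclohex-1-en-1-yl)deca-3,7-dien-1-ol | OCC/C=C(\CO[Si](C(C)C)(C(C)C)C(C)C)CC/C=C(\C)CCC1=C(C)CCCC1(C)C | intermediate
17 | methyl (triphenyl-λ5-phosphanylidene)acetate | COC(=O)C=P(c1ccccc1)(c1ccccc1)c1ccccc1 | starting material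
18 | tert-butyl bromoacetate | BrCC(=O)OC(C)(C)C | starting material
19 | [4-(tert-butoxy)-1-methoxy-1,4-dioxobutan-2-yl]triphenylphosphonium bromide | [Br-].COC(=O)C(CC(=O)OC(C)(C)C)[P+](c1ccccc1)(c1ccccc1)c1ccccc1 | intermediate (not isolated)
20 | 4-tert-butyl 1-methyl 2-(triphenyl-λ5-phosphanylidene)butanedioate | COC(=O)C(CC(=O)OC(C)(C)C)=P(c1ccccc1)(c1ccccc1)c1ccccc1 | intermediate
21 | (3Z,7E)-8-methyl-4-{[(triisopropylsilyl)oxy]methyl}-10-(2,6,6-trimethylcyclohex-1-en-1-yl)deca-3,7-dienal | O=CC/C=C(\CO[Si](C(C)C)(C(C)C)C(C)C)CC/C=C(\C)CCC1=C(C)CCCC1(C)C | intermediate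
22 | 4-tert-butyl 1-methyl (2E)-2-[(3Z,7E)-8-methyl-4-{[(triisopropylsilyl)oxy]methyl}-10-(2,6,6-trimethylcyclohex-1-en-1-yl)deca-3,7-dien-1-ylidene]butanedioate | COC(=O)/C(CC(=O)OC(C)(C)C)=C/C/C=C(\CO[Si](C(C)C)(C(C)C)C(C)C)CC/C=C(\C)CCC1=C(C)CCCC1(C)C | intermediate
23 | tert-butyl (3E,6Z,10E)-3-(hydroxymethyl)-11-methyl-7-{[(triisopropylsilyl)oxy]methyl}-13-(2,6,6-trimethylcyclohex-1-en-1-yl)trideca-3,6,10-trienoate | CC(C)(C)OC(=O)C/C(CO)=C\C/C=C(\CO[Si](C(C)C)(C(C)C)C(C)C)CC/C=C(\C)CCC1=C(C)CCCC1(C)C | intermediate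
24 | tert-butyl 2-[(2S,3S)-2-(hydroxymethyl)-3-{(2Z,6E)-7-methyl-3-{[(triisopropylsilyl)oxy]methyl}-9-(2,6,6-trimethylcyclohex-1-en-1-yl)nona-2,6-dien-1-yl}oxiran-2-yl]acetate | CC(C)(C)OC(=O)C[C@@]1(CO)O[C@H]1C/C=C(\CO[Si](C(C)C)(C(C)C)C(C)C)CC/C=C(\C)CCC2=C(C)CCCC2(C)C | intermediate
25 | (4S,5R)-2-tert-butoxy-4-(hydroxymethyl)-5-{(2Z,6E)-7-methyl-3-{[(triisopropylsilyl)oxy]methyl}-9-(2,6,6-trimethylcyclohex-1-en-1-yl)nona-2,6-dien-1-yl}-4-[(trifluoroboranuidyl)oxy]-4,5-dihydro-3H-furan-1-ium (inner salt) | CC(C)(C)OC1=[O+][C@H](C/C=C(\CO[Si](C(C)C)(C(C)C)C(C)C)CC/C=C(\C)CCC2=C(C)CCCC2(C)C)[C@](CO)(O[B-](F)(F)F)C1 | intermediate (not isolated)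
26 | (4S,5R)-4-hydroxy-4-(hydroxymethyl)-5-{(2Z,6E)-7-methyl-3-{[(triisopropylsilyl)oxy]methyl}-9-(2,6,6-trimethylcyclohex-1-en-1-yl)nona-2,6-dien-1-yl}oxolan-2-one | O=C1C[C@](O)(CO)[C@@H](C/C=C(\CO[Si](C(C)C)(C(C)C)C(C)C)CC/C=C(\C)CCC2=C(C)CCCC2(C)C)O1 | intermediate
27 | (4S,5R)-4-{[(tert-butyldimethylsilyl)oxy]methyl}-4-hydroxy-5-{(2Z,6E)-7-methyl-3-{[(triisopropylsilyl)oxy]methyl}-9-(2,6,6-trimethylcyclohex-1-en-1-yl)nona-2,6-dien-1-yl}oxolan-2-one | O=C1C[C@](O)(CO[Si](C)(C)C(C)(C)C)[C@@H](C/C=C(\CO[Si](C(C)C)(C(C)C)C(C)C)CC/C=C(\C)CCC2=C(C)CCCC2(C)C)O1 | intermediate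
28 | (2R,3S)-3-{[(tert-butyldimethylsilyl)oxy]methyl}-2-{(2Z,6E)-7-methyl-3-{[(triisopropylsilyl)oxy]methyl}-9-(2,6,6-trimethylcyclohex-1-en-1-yl)nona-2,6-dien-1-yl}-5-oxooxolan-3-yl methanesulfonate | O=C1C[C@](OS(C)(=O)=O)(CO[Si](C)(C)C(C)(C)C)[C@@H](C/C=C(\CO[Si](C(C)C)(C(C)C)C(C)C)CC/C=C(\C)CCC2=C(C)CCCC2(C)C)O1 | intermediate (not isolated)
29 | (5R)-4-{[(tert-butyldimethylsilyl)oxy]methyl}-5-{(2Z,6E)-7-methyl-3-{[(triisopropylsilyl)oxy]methyl}-9-(2,6,6-trimethylcyclohex-1-en-1-yl)nona-2,6-dien-1-yl}furan-2(5H)-one | O=C1C=C(CO[Si](C)(C)C(C)(C)C)[C@@H](C/C=C(\CO[Si](C(C)C)(C(C)C)C(C)C)CC/C=C(\C)CCC2=C(C)CCCC2(C)C)O1 | intermediate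
30 | (6Z)-neomanoalide, (5R)-4-(hydroxymethyl)-5-[(2Z,6E)-3-(hydroxymethyl)-7-methyl-9-(2,6,6-trimethylcyclohex-1-en-1-yl)nona-2,6-dien-1-yl]furan-2(5H)-one | CC1=C(CC/C(C)=C/CC/C(=C/C[C@H]2OC(=O)C=C2CO)CO)C(C)(C)CCC1 | target

## Step count and least certain steps

Total step count: 15 (steps 1–15; step 7 prepares ylide 20 on a side branch). Longest linear sequence: 14 steps (steps 1–6 and 8–15, from 1).

Step 12 (key step). The most likely failure is ionisation of the activated oxirane at the tertiary C4 before the ester oxygen reaches C5, followed by a hydride shift or elimination. A second risk is acid-catalysed transfer of the lactone acyl group to the free primary hydroxyl after ring closure, which is possible because both hydroxyls are γ to the carbonyl. The fallback sets out from 24 and opens the epoxy alcohol intermolecularly. Ti(OiPr)4 with benzoic acid delivers benzoate to C5 of the chelated 2,3-epoxy alcohol with inversion and gives benzoate diol F1. TBSCl and imidazole cap the primary hydroxyl to give silyl ether F2. K2CO3 in methanol removes the benzoate to give dihydroxy ester F3. Warm PPTS in toluene then closes the lactone by acyl substitution at the tert-butyl ester, which leaves C5 untouched. The fallback comes back to the route at 27.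

Step 9. The most likely failure is migration of the C7=C8 double bond of 21 into conjugation with the aldehyde during the slow reaction with the hindered ylide, which would also erode the Z geometry. The fallback sets out from 14 and avoids the aldehyde. Alkenyllithium 15, made as in step 6, is quenched with Bu3SnCl to give alkenylstannane F4. Ylide 20 and chloroacetaldehyde give allylic chloride F5. A Stille coupling of F4 with F5 (Pd2(dba)3 as the source of zerovalent palladium, tri(2-furyl)phosphine, THF) forms C6–C7 at the unsubstituted terminus of the allyl unit. The fallback comes back at 22 and replaces steps 6, 8 and 9.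

Step 4. The most likely failures are consumption of Grignard reagent 10 by the acetylenic C–H of 11 and incomplete carbometalation with a long-chain reagent, both of which waste material derived from 8. The fallback sets out from 8. Grignard reagent 10 is added to silyloxy Weinreb amide F6, prepared from 2-hydroxy-N-methoxy-N-methylacetamide and TIPSCl, to give α-silyloxy ketone F7. A Wittig reaction of F7 with the non-stabilised ylide from [3-(tert-butyldimethylsilyloxy)propyl]triphenylphosphonium bromide and KN(SiMe3)2 is expected to place the new chain cis to the silyloxymethyl group, as α-alkoxy ketones generally do, and gives bis-silyl ether F8. Selective methanolysis of the primary tert-butyldimethylsilyl ether (PPTS, MeOH, 0 °C) brings the fallback back at 16, replacing steps 4–6.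

Step 6. The most likely failures are 1,4 O→C silyl migration in alkenyllithium 15 on warming and protonation of 15 before it opens the epoxide. The fallback sets out from 14. A Stille coupling with tributyl(vinyl)stannane (Pd(PPh3)4, DMF) gives diene F9. Hydroboration of the terminal vinyl group with 9-BBN, followed by NaOH/H2O2, gives the primary alcohol. The fallback comes back at 16.

Step 10. The most likely failure is loss of chemoselectivity: partial reduction of the tert-butyl ester, or lactonisation of the aluminium alkoxide onto it during work-up. The fallback sets out from 22. LiOH in THF/water hydrolyses only the methyl ester to carboxylic acid F10. Activation with isobutyl chloroformate and N-methylmorpholine at −15 °C, followed by NaBH4, reduces this carboxyl group alone. The fallback comes back at 23.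

## Further compounds

F1 | step 12 | tert-butyl (3S,4R,6Z,10E)-4-(benzoyloxy)-3-hydroxy-3-(hydroxymethyl)-11-methyl-7-{[(triisopropylsilyl)oxy]methyl}-13-(2,6,6-trimethylcyclohex-1-en-1-yl)trideca-6,10-dienoate | CC(C)(C)OC(=O)C[C@](O)(CO)[C@H](OC(=O)c1ccccc1)C/C=C(\CO[Si](C(C)C)(C(C)C)C(C)C)CC/C=C(\C)CCC1=C(C)CCCC1(C)C
F2 | step 12 | tert-butyl (3S,4R,6Z,10E)-4-(benzoyloxy)-3-{[(tert-butyldimethylsilyl)oxy]methyl}-3-hydroxy-11-methyl-7-{[(triisopropylsilyl)oxy]methyl}-13-(2,6,6-trimethylcyclohex-1-en-1-yl)trideca-6,10-dienoate | CC(C)(C)OC(=O)C[C@](O)(CO[Si](C)(C)C(C)(C)C)[C@H](OC(=O)c1ccccc1)C/C=C(\CO[Si](C(C)C)(C(C)C)C(C)C)CC/C=C(\C)CCC1=C(C)CCCC1(C)C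
F3 | step 12 | tert-butyl (3S,4R,6Z,10E)-3-{[(tert-butyldimethylsilyl)oxy]methyl}-3,4-dihydroxy-11-methyl-7-{[(triisopropylsilyl)oxy]methyl}-13-(2,6,6-trimethylcyclohex-1-en-1-yl)trideca-6,10-dienoate | CC(C)(C)OC(=O)C[C@](O)(CO[Si](C)(C)C(C)(C)C)[C@H](O)C/C=C(\CO[Si](C(C)C)(C(C)C)C(C)C)CC/C=C(\C)CCC1=C(C)CCCC1(C)C
F4 | step 9 | tributyl{(1Z)-2-[(3E)-4-methyl-6-(2,6,6-trimethylcyclohex-1-en-1-yl)hex-3-en-1-yl]-3-[(triisopropylsilyl)oxy]prop-1-en-1-yl}stannane | CCCC[Sn](CCCC)(CCCC)/C=C(\CO[Si](C(C)C)(C(C)C)C(C)C)CC/C=C(\C)CCC1=C(C)CCCC1(C)C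
F5 | step 9 | 4-tert-butyl 1-methyl (2E)-2-(2-chloroethylidene)butanedioate | COC(=O)/C(CC(=O)OC(C)(C)C)=C/CCl
F6 | step 4 | N-methoxy-N-methyl-2-[(triisopropylsilyl)oxy]acetamide | CON(C)C(=O)CO[Si](C(C)C)(C(C)C)C(C)C
F7 | step 4 | (5E)-6-methyl-1-[(triisopropylsilyl)oxy]-8-(2,6,6-trimethylcyclohex-1-en-1-yl)oct-5-en-2-one | CC(C)[Si](OCC(=O)CC/C=C(\C)CCC1=C(C)CCCC1(C)C)(C(C)C)C(C)C
F8 | step 4 | tert-butyl{[(3Z,7E)-8-methyl-4-{[(triisopropylsilyl)oxy]methyl}-10-(2,6,6-trimethylcyclohex-1-en-1-yl)deca-3,7-dien-1-yl]oxy}dimethylsilane | CC(C)(C)[Si](C)(C)OCC/C=C(\CO[Si](C(C)C)(C(C)C)C(C)C)CC/C=C(\C)CCC1=C(C)CCCC1(C)C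
F9 | step 6 | {[(2Z)-2-[(3E)-4-methyl-6-(2,6,6-trimethylcyclohex-1-en-1-yl)hex-3-en-1-yl]penta-2,4-dien-1-yl]oxy}tri(propan-2-yl)silane | C=C/C=C(\CO[Si](C(C)C)(C(C)C)C(C)C)CC/C=C(\C)CCC1=C(C)CCCC1(C)C
F10 | step 10 | (2E,5Z,9E)-2-[2-(tert-butoxy)-2-oxoethyl]-10-methyl-6-{[(triisopropylsilyl)oxy]methyl}-12-(2,6,6-trimethylcyclohex-1-en-1-yl)dodeca-2,5,9-trienoic acid | OC(=O)/C(CC(=O)OC(C)(C)C)=C/C/C=C(\CO[Si](C(C)C)(C(C)C)C(C)C)CC/C=C(\C)CCC1=C(C)CCCC1(C)C
A1 | alternative 1 | (6R)-3-bromo-2-methoxy-6-[(triisopropylsilyl)ethynyl]-5,6-dihydro-2H-pyran (one anomer drawn) | CO[C@H]1O[C@@H](C#C[Si](C(C)C)(C(C)C)C(C)C)CC=C1Br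
A2 | alternative 1 | (2R)-2-[(triisopropylsilyl)ethynyl]-2,3-dihydrofuran | C1=CO[C@@H](C#C[Si](C(C)C)(C(C)C)C(C)C)C1
A3 | alternative 2 | methyl (2R,4Z,8E)-2-hydroxy-5-(hydroxymethyl)-9-methyl-11-(2,6,6-trimethylcyclohex-1-en-1-yl)undeca-4,8-dienoate | CC1=C(CC/C(C)=C/CC/C(=C/C[C@@H](O)C(=O)OC)CO)C(C)(C)CCC1
A4 | alternative 2 | methyl (2R)-oxirane-2-carboxylate | COC(=O)[C@H]1CO1
A5 | alternative 3 | (5R)-4-{[(tert-butyldimethylsilyl)oxy]methyl}-5-[(2Z,6E)-3-{[(tert-butyldimethylsilyl)oxy]methyl}-7-methyl-9-(2,6,6-trimethylcyclohex-1-en-1-yl)nona-2,6-dien-1-yl]furan-2(5H)-one | CC1=C(CC/C(C)=C/CC/C(=C/C[C@H]2OC(=O)C=C2CO[Si](C)(C)C(C)(C)C)CO[Si](C)(C)C(C)(C)C)C(C)(C)CCC1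
A6 | alternative 3 | methyl (2Z)-4-[(tert-butyldimethylsilyl)oxy]-3-iodobut-2-enoate | COC(=O)/C=C(\I)CO[Si](C)(C)C(C)(C)C
A7 | alternative 3 | (3Z,7E)-4-{[(tert-butyldimethylsilyl)oxy]methyl}-8-methyl-10-(2,6,6-trimethylcyclohex-1-en-1-yl)deca-3,7-dienal | O=CC/C=C(\CO[Si](C)(C)C(C)(C)C)CC/C=C(\C)CCC1=C(C)CCCC1(C)C
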